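**Plan**

1. Retrosynthesis: the three O-benzyl groups come off last; the isoflavone is traced back through a 4-methoxycoumarin to a 3-aryl-4-hydroxycoumarin, whose ring C is cut at O1–C2 and C4–C4a into 3,5-bis(benzyloxy)phenol and a ring B arylmalonate.
2. Enabling feature: C2 and C4 of ring C are the two identical ester carbons of one malonate, and ring A (1,3,5-trioxygenated) has one free oxygen flanked by two identical ortho carbons, so the annulation has no regiochemical choice and C3 already carries ring B.
3. The malonate is cut at C3–C(ester) (diethyl carbonate) and at the ring B–C3 bond (ethyl chlorooxoacetate on a symmetric tetraoxygenated benzene made from 2,4,6-trimethoxybenzaldehyde).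
4. Forward order: ring A phenol and ring B malonate are made separately, ring C closes between them, the C2 oxygen is removed by hydride reduction and acid-induced transposition, and hydrogenolysis frees the three hydroxyls.
5. Stereochemistry: the target has no stereocentre; the only stereocentres on the way are transient and racemic.

Key step: step 7

Remark: benzyl is used for all three hydroxyls that are free in the target, so the three ring B methyl ethers stay distinct and a single hydrogenolysis ends the route.

**Route**

Step 1
Reactants: 1 phloroglucinol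
Product: 2 3,5-bis(benzyloxy)phenol
Conditions: BnBr (2.0 equiv), K2CO3, DMF, 0 °C to rt
Reagents that add atoms: benzyl bromide, BrCc1ccccc1
Why: Williamson etherification of two of the three equivalent phenoxide oxygens with the bromide as limiting reagent should give the dibenzyl ether, to be separated by chromatography from mono- and tribenzyl ethers and C-benzylated material.

Step 2
Reactants: 3 2,4,6-trimethoxybenzaldehyde
Product: 5 2,4,6-trimethoxyphenol, via 2,4,6-trimethoxyphenyl formate 4 (not isolated)
Conditions: 30% aq. H2O2, H2SO4 (cat.), MeOH, rt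
Reagents that add atoms: hydrogen peroxide, OO
Why: Acid-catalysed Dakin oxidation (Baeyer–Villiger-type aryl migration, favoured by the ortho and para methoxy groups) should give formate 4, which the acidic methanol cleaves to the phenol.

Step 3
Reactants: 5 2,4,6-trimethoxyphenol
Product: 6 2-(benzyloxy)-1,3,5-trimethoxybenzene
Conditions: BnBr, K2CO3, DMF, rt, under N2
Reagents that add atoms: benzyl bromide, BrCc1ccccc1
Why: Williamson etherification of the acidic, air-sensitive phenol should proceed cleanly since no other nucleophilic site is present.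

Step 4
Reactants: 6 2-(benzyloxy)-1,3,5-trimethoxybenzene; 7 ethyl chlorooxoacetate
Product: 8 ethyl 2-[3-(benzyloxy)-2,4,6-trimethoxyphenyl]-2-oxoacetate
Conditions: TiCl4 (1.1 equiv), CH2Cl2, −78 to −40 °C; ice-water quench
Reagents that add atoms: none
Why: Friedel–Crafts acylation at one of the two equivalent ring carbons, each flanked by two methoxy groups and para to a third, should stop at monoacylation, and the low temperature is chosen to spare the benzyl ether.

Step 5
Reactants: 8 ethyl 2-[3-(benzyloxy)-2,4,6-trimethoxyphenyl]-2-oxoacetate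
Product: 10 ethyl 2-[3-(benzyloxy)-2,4,6-trimethoxyphenyl]acetate, via ethyl aryl(hydroxy)acetate 9 (not isolated)
Conditions: Et3SiH (3 equiv), CF3CO2H, CH2Cl2, 0 °C to rt
Reagents that add atoms: none
Why: Ionic hydrogenation should reduce the protonated aryl ketone to racemic alcohol 9, whose benzylic C–O bond ionises under stabilisation by the trialkoxyaryl ring and takes a second hydride, leaving the ester untouched.

Step 6
Reactants: 10 ethyl 2-[3-(benzyloxy)-2,4,6-trimethoxyphenyl]acetate; 11 diethyl carbonate
Product: 12 diethyl 2-[3-(benzyloxy)-2,4,6-trimethoxyphenyl]malonate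
Conditions: NaH (2.5 equiv), 11 (excess), THF, reflux; then cold 1 M HCl
Reagents that add atoms: none
Why: Crossed Claisen condensation of the ester enolate with diethyl carbonate is driven forward by irreversible deprotonation of the arylmalonate formed.

Step 7
Reactants: 2 3,5-bis(benzyloxy)phenol; 12 diethyl 2-[3-(benzyloxy)-2,4,6-trimethoxyphenyl]malonate
Product: 14 5,7-bis(benzyloxy)-3-[3-(benzyloxy)-2,4,6-trimethoxyphenyl]-4-hydroxy-2H-chromen-2-one, via mixed aryl ethyl malonate 13 (not isolated)
Conditions: Ph2O, 250 °C, N2 sweep, EtOH distilled out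
Reagents that add atoms: none
Why: At 250 °C the phenol oxygen of 2 is acylated by one ester group of 12 in a thermal transesterification that gives mixed ester 13 and forms O1–C2, and removal of ethanol pulls this equilibrium forward. The remaining ethyl ester carbon then acylates the ring carbon ortho to the new aryl ester with loss of a second ethanol, forming C4–C4a, and the product tautomerises to the 4-hydroxycoumarin. The closest known reaction type is the thermal condensation of electron-rich phenols with substituted malonic esters to 3-substituted 4-hydroxycoumarins. Ring C closes in a 6-exo mode as an intramolecular Friedel–Crafts-type C-acylation, the attacked carbonyl oxygen staying outside the new ring as the 4-hydroxyl, and no stereocentre is formed. The step needs only mono-annulation, which the substrate secures: 2 has a single free hydroxyl, its two ortho carbons are equivalent and each is activated by an ortho and a para benzyloxy group, and the two ester carbons of 12 are equivalent. Aryl benzyl ethers are expected to survive the short heating, as they do in other cyclisations run in diphenyl ether at this temperature.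

Step 8
Reactants: 14 5,7-bis(benzyloxy)-3-[3-(benzyloxy)-2,4,6-trimethoxyphenyl]-4-hydroxy-2H-chromen-2-one
Product: 15 5,7-bis(benzyloxy)-3-[3-(benzyloxy)-2,4,6-trimethoxyphenyl]-4-methoxy-2H-chromen-2-one
Conditions: Me2SO4, K2CO3, acetone, reflux
Reagents that add atoms: dimethyl sulfate, COS(=O)(=O)OC
Why: O-alkylation of the ambident 4-hydroxycoumarin anion with a hard sulfate electrophile in acetone should favour the 4-methoxycoumarin over the 2-methoxychromone isomer, the usual outcome for 3-aryl-4-hydroxycoumarins bearing a 5-alkoxy group.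

Step 9
Reactants: 15 5,7-bis(benzyloxy)-3-[3-(benzyloxy)-2,4,6-trimethoxyphenyl]-4-methoxy-2H-chromen-2-one
Product: 17 5,7-bis(benzyloxy)-3-[3-(benzyloxy)-2,4,6-trimethoxyphenyl]-4H-chromen-4-one, via 4-methoxy-2H-chromen-2-ol lactol 16 (not isolated)
Conditions: i-Bu2AlH (1.2 equiv), CH2Cl2, −78 °C; then 2 M aq. HCl, THF, −78 °C to rt
Reagents that add atoms: water, O
Why: Proposed new method: hydride should add to the lactone carbonyl C2 of the vinylogous carbonate and the aluminate should hold at −78 °C, as in the reduction of coumarins to 2H-chromen-2-ols; aqueous acid then ionises the C2 hydroxyl of racemic lactol 16 to a 4-methoxybenzopyrylium ion stabilised by the 5,7-dioxygenated ring, water adds at C4 and methanol is expelled, the chromone being the thermodynamic sink; the closest known reaction type is the Stork–Danheiser-type transposition, hydride reduction then acid treatment of β-alkoxy enones and β-alkoxy unsaturated lactones.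

Step 10
Reactants: 17 5,7-bis(benzyloxy)-3-[3-(benzyloxy)-2,4,6-trimethoxyphenyl]-4H-chromen-4-one
Product: 18 5,7-dihydroxy-3-(3-hydroxy-2,4,6-trimethoxyphenyl)-4H-chromen-4-one
Conditions: H2 (1 atm), 10% Pd/C, EtOAc–MeOH, rt
Reagents that add atoms: none
Why: Hydrogenolysis of the three aryl benzyl ethers should leave the methyl ethers and the chromone C2=C3 bond, which is conjugated and shielded by the doubly ortho-substituted ring B, provided the reaction is stopped after three equivalents of hydrogen.

**Compound list**

1 | phloroglucinol | Oc1cc(O)cc(O)c1 | starting material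
2 | 3,5-bis(benzyloxy)phenol | Oc1cc(OCc2ccccc2)cc(OCc2ccccc2)c1 | intermediate
3 | 2,4,6-trimethoxybenzaldehyde | COc1cc(OC)c(C=O)c(OC)c1 | starting material
4 | 2,4,6-trimethoxyphenyl formate | COc1cc(OC)c(OC=O)c(OC)c1 | intermediate
5 | 2,4,6-trimethoxyphenol | COc1cc(OC)c(O)c(OC)c1 | intermediate
6 | 2-(benzyloxy)-1,3,5-trimethoxybenzene | COc1cc(OC)c(OCc2ccccc2)c(OC)c1 | intermediate
7 | ethyl chlorooxoacetate | CCOC(=O)C(Cl)=O | starting material
8 | ethyl 2-[3-(benzyloxy)-2,4,6-trimethoxyphenyl]-2-oxoacetate | CCOC(=O)C(=O)c1c(OC)cc(OC)c(OCc2ccccc2)c1OC | intermediate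
9 | ethyl 2-[3-(benzyloxy)-2,4,6-trimethoxyphenyl]-2-hydroxyacetate (racemic) | CCOC(=O)C(O)c1c(OC)cc(OC)c(OCc2ccccc2)c1OC | intermediate
10 | ethyl 2-[3-(benzyloxy)-2,4,6-trimethoxyphenyl]acetate | CCOC(=O)Cc1c(OC)cc(OC)c(OCc2ccccc2)c1OC | intermediate
11 | diethyl carbonate | CCOC(=O)OCC | starting material
12 | diethyl 2-[3-(benzyloxy)-2,4,6-trimethoxyphenyl]malonate | CCOC(=O)C(C(=O)OCC)c1c(OC)cc(OC)c(OCc2ccccc2)c1OC | intermediate
13 | 3,5-bis(benzyloxy)phenyl ethyl 2-[3-(benzyloxy)-2,4,6-trimethoxyphenyl]malonate (racemic) | CCOC(=O)C(C(=O)Oc1cc(OCc2ccccc2)cc(OCc2ccccc2)c1)c1c(OC)cc(OC)c(OCc2ccccc2)c1OC | intermediate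
14 | 5,7-bis(benzyloxy)-3-[3-(benzyloxy)-2,4,6-trimethoxyphenyl]-4-hydroxy-2H-chromen-2-one | COc1cc(OC)c(-c2c(O)c3c(OCc4ccccc4)cc(OCc4ccccc4)cc3oc2=O)c(OC)c1OCc1ccccc1 | intermediate
15 | 5,7-bis(benzyloxy)-3-[3-(benzyloxy)-2,4,6-trimethoxyphenyl]-4-methoxy-2H-chromen-2-one | COc1cc(OC)c(-c2c(OC)c3c(OCc4ccccc4)cc(OCc4ccccc4)cc3oc2=O)c(OC)c1OCc1ccccc1 | intermediate
16 | 5,7-bis(benzyloxy)-3-[3-(benzyloxy)-2,4,6-trimethoxyphenyl]-4-methoxy-2H-chromen-2-ol (racemic) | COC1=C(c2c(OC)cc(OC)c(OCc3ccccc3)c2OC)C(O)Oc2cc(OCc3ccccc3)cc(OCc3ccccc3)c21 | intermediate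
17 | 5,7-bis(benzyloxy)-3-[3-(benzyloxy)-2,4,6-trimethoxyphenyl]-4H-chromen-4-one | COc1cc(OC)c(-c2coc3cc(OCc4ccccc4)cc(OCc4ccccc4)c3c2=O)c(OC)c1OCc1ccccc1 | intermediate
18 | 5,7-dihydroxy-3-(3-hydroxy-2,4,6-trimethoxyphenyl)-4H-chromen-4-one | COc1cc(OC)c(-c2coc3cc(O)cc(O)c3c2=O)c(OC)c1O | target

**Step count**

Total steps: 10. Longest linear sequence: 9 steps (steps 2 to 10, from 2,4,6-trimethoxybenzaldehyde).

**Steps most likely to fail**

Step 9. The lactol aluminate may open to the phenoxide enal and take a second hydride, or the ionised lactol may not transfer water to C4 cleanly. The fallback sets out from compound 14 and comes back at compound 17; it gives up the C2 carbon and brings it in again, and step 8 is then not needed. Compound 14 is heated with aqueous NaOH in ethanol, which opens the lactone and decarboxylates the β-keto acid to the deoxybenzoin 1-[2,4-bis(benzyloxy)-6-hydroxyphenyl]-2-[3-(benzyloxy)-2,4,6-trimethoxyphenyl]ethan-1-one F1. Heating F1 with N,N-dimethylformamide dimethyl acetal in toluene should form the enaminone at the methylene and close ring C with loss of dimethylamine, the standard one-carbon isoflavone closure, to give 17.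

Step 7. Benzyl groups may migrate or be lost during the heating, and acyl transfer from the doubly ortho-substituted arylmalonate may be slow. The fallback sets out from compound 10 and comes back at compound 14; it closes ring C by an intramolecular Claisen condensation at low temperature instead. Ester 10 is saponified (LiOH, THF–water) to [3-(benzyloxy)-2,4,6-trimethoxyphenyl]acetic acid F2. Commercial methyl 2,4,6-trihydroxybenzoate (COC(=O)c1c(O)cc(O)cc1O) is dibenzylated (BnBr, K2CO3, acetone), the hydrogen-bonded hydroxyl being spared, to methyl 2,4-bis(benzyloxy)-6-hydroxybenzoate F3. F2 and F3 are joined with dicyclohexylcarbodiimide and 4-(dimethylamino)pyridine to methyl 2,4-bis(benzyloxy)-6-({[3-(benzyloxy)-2,4,6-trimethoxyphenyl]acetyl}oxy)benzoate F4. Treating F4 with KOt-Bu in THF should make the arylacetate enolate attack the neighbouring methyl ester and, after acidification, give 14.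

Step 5. Acid-induced loss of the benzyl group or protodeacylation of the electron-rich ring may outrun hydride transfer to the twisted keto group. The fallback sets out from compound 8 and comes back at compound 10; it replaces the cationic deoxygenation by electron transfer. Keto ester 8 is reduced with NaBH4 in ethanol at 0 °C to alcohol 9, now isolated, and 9 is acetylated (Ac2O, pyridine) to ethyl 2-(acetyloxy)-2-[3-(benzyloxy)-2,4,6-trimethoxyphenyl]acetate F5. SmI2 in THF–HMPA with methanol as proton source should cleave the α-acetoxy group of F5 reductively and give 10.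

**Further compounds**

F1 | step 9 | 1-[2,4-bis(benzyloxy)-6-hydroxyphenyl]-2-[3-(benzyloxy)-2,4,6-trimethoxyphenyl]ethan-1-one | COc1cc(OC)c(CC(=O)c2c(O)cc(OCc3ccccc3)cc2OCc2ccccc2)c(OC)c1OCc1ccccc1
F2 | step 7 | [3-(benzyloxy)-2,4,6-trimethoxyphenyl]acetic acid | OC(=O)Cc1c(OC)cc(OC)c(OCc2ccccc2)c1OC
F3 | step 7 | methyl 2,4-bis(benzyloxy)-6-hydroxybenzoate | COC(=O)c1c(O)cc(OCc2ccccc2)cc1OCc1ccccc1
F4 | step 7 | methyl 2,4-bis(benzyloxy)-6-({[3-(benzyloxy)-2,4,6-trimethoxyphenyl]acetyl}oxy)benzoate | COC(=O)c1c(OC(=O)Cc2c(OC)cc(OC)c(OCc3ccccc3)c2OC)cc(OCc2ccccc2)cc1OCc1ccccc1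
F5 | step 5 | ethyl 2-(acetyloxy)-2-[3-(benzyloxy)-2,4,6-trimethoxyphenyl]acetate (racemic) | CCOC(=O)C(OC(C)=O)c1c(OC)cc(OC)c(OCc2ccccc2)c1OC
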